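Start from the late hours of this flask, when the pace hangs on how much nucleophile is still free to react.

    nucleophile ⇌ dormant form (K1 = 1.0, k1 = 0.12 h⁻¹)
    electrophile + nucleophile → acid set free + product (k2 = 0.49 M⁻¹ h⁻¹)
    nucleophile + acid set free ⇌ idle adduct, settled at all times (K3 = 86 M⁻¹)
    nucleophile + acid set free ⇌ protonated nucleophile, settled at all times (K4 = 12000 M⁻¹)

electrophile 0.13 M; time 2.5 d

- amounts and yields of acid set free count idle adduct too
- the amount of nucleophile is what is sought; it is there from the start
- run time (flask): 2.5 d

- the equivalents of nucleophile at which the part of the electrophile that has reacted at 2.5 d is just 80%

What does one electrophile cost? Suppose each acid set free takes a second nucleophile: at the target from 2 equiv, the free pool (nucleophile and dormant form together) is then 0.0520 M. Even with half of that pool as nucleophile, protonated nucleophile outweighs unbound acid by 12000 M⁻¹ times [nucleophile], which is 312, far above one, so keep the supposition and begin at 2 equiv.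

How much of the free pool stands ready at any moment? Step 1 relaxes with a half-life of 2.89 h, much shorter than 2.5 d, so treat it as a pre-equilibrium. With K1 at 1.0, half of the free pool is nucleophile and the rest is dormant form.

Does 2 equiv get there? Let x be the part of the electrophile reacted. Then [nucleophile] and [electrophile] both follow 1−x, and x/(1−x) grows in step with time. Call its value at the asked time the reach, twice k2 times the electrophile charge times the time, divided by one plus K1: 3.82. The target of 80% needs 4.00, and this reach gives 79.3%. Ignoring the start, I commit to a shade above 2 equiv.

The forecast gives 2.05 equiv, holding that “the early head start before it equilibrates with the dormant form nearly cancels the later lag in its release”.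

The flask needs 2.04 equiv, so the forecast holds. Now take the binding away at a round 2 equiv, still ignoring the start, and each electrophile costs one nucleophile. The natural logarithm of the free pool over 2[electrophile] then reaches the reach divided by 2, which is 1.91, and this reckons 92.0% reacted at 2.5 d. The run with nothing binding acid set free stands at 93.1%.

(The numbers are made up, and the outcome is calculated.)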